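## Analysis of the target

The target 27 is a trans-dihydroflavonol: a 2,3-dihydro-4H-chromen-4-one (rings A and C) that carries a 4-hydroxyphenyl ring B at C2 and a hydroxyl at C3. Both stereocenters are R; H-2 and H-3 are trans, so O1 and O3 are anti along the chain aryl–C2–C3–C4. Ring A is fully differentiated: methoxy at C5, geranyl at C6, hydroxyl at C7, hydrogen at C8, the ring oxygen on C8a and the carbonyl on C4a. The sensitive groups are the geranyl chain (two trisubstituted alkenes that cyclise onto a neighbouring phenol under acid and exclude hydrogenolysis) and the β-aryloxy ketone of ring C, which base opens by retro-oxa-Michael reaction with loss of C2 and C3. The free phenols are also oxidisable. The difficulty is ring A: substitution of a phloroglucinol ketone rarely separates C6 from C8 for the geranyl group, and methylation goes to O7 before the hydrogen-bonded O5. The strategy rests on pairing the six ring A carbons as C4a–C5, C6–C7 and C8–C8a. Each pair carries exactly one oxygen (O5, O7, O1) and therefore equals an oxygenated alkyne, and the four atoms C4, C3, C2 and O1 of ring C tie C4a to C8a, which makes two of the pairs one 1,7-diyne.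

## Retrosynthetic reasoning

27 from 26. Only three O–Si bonds are cut. All three hydroxyls are masked as silyl ethers so that one buffered fluoride treatment is the whole endgame and neither acid nor base meets the geranyl chain or ring C.

26 from 19 and 25. C4a–C8a, C5–C6 and C7–C8 are cut, which dissolves rings A and C together. Cutting here, rather than at any aryl–substituent bond, means every ring A substituent arrives on an alkyne carbon: the methyl ether on C5 of the ynone, the lone hydrogen on C8 of the ethynyl ether, the geranyl group and O7 on the siloxyalkyne 25. The forward reaction must join a tethered diyne with one monoalkyne at room temperature and in one orientation.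

25 from 22, and 22 from 20 and 21. The O7–C7 bond is cut back to the acetylide 23, which is oxidised to the ynolate 24 and silylated on oxygen. The C–C bond between the geranyl terminus and the alkyne is cut to an allylic bromide and an ethynyl Grignard reagent. This takes two steps from 20, and the E alkene is never touched.

19 from 18, 18 from 16, 16 from 13 and 15. The ynone carbonyl is made last, by oxidation of the carbinol 18, because an alkoxy ynone tolerates neither an alkyllithium nor a nucleophile. The ethynyl ether is carried as the dichlorovinyl ether until 16; it is released there by an alkyllithium (through 17), when the only other reactive group is an alkoxide. The C4–C4a bond is cut to the aldehyde 13 and the acetylide 15, which is made in the flask from 14 and brings C4a, C5 and the O5 methyl group.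

13 from 12, 11 and 10. These steps only adjust O3 and C4. The acetonide of 10 is opened to the diol 11, both hydroxyls are silylated (12), and the primary silyl ether alone is oxidised to the aldehyde. The dichlorovinyl ether survives the mild acid and the oxidation; a free ethynyl ether would not.

10 from 7 and 8. The O1–C8a bond is cut to the potassium alkoxide 9 and trichloroethylene. This has to happen on 7 because the alkoxide allows no β-carbonyl (retro-aldol cleavage) and no silyl ether on the neighbouring oxygen (1,2-silyl migration). The acetonide over O3 and the future C4 oxygen meets both conditions. The phenol carries a triisopropylsilyl group since smaller aryl silyl ethers are transferred to alkoxides.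

7 from 6, 6 from 5 and 4, 5 from 2, 2 from 1, 4 from 3. C3 comes from the chiral pool as the (S)-glycerate acetonide 3. The aryl–C2 bond is cut to the aryllithium 5 and the Weinreb amide 4. C2 is set by chelation-controlled reduction of ketone 6, which gives the anti relation that becomes the 2,3-trans relation of 27. Both absolute configurations are thus fixed by the choice of 3.

## Alternatives that were turned down

Alternative 1: The C2–C3 bond is cut. In the forward direction the divalent rhodium carboxylate Rh2(PTTL)4 (whichever enantiomer gives the 2S product) decomposes the ring A diazoketone A2, and the carbene at C3 inserts into one enantiotopic benzylic C–H bond of the O8a benzyl ether to give the flavanone A1.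
- For it: the step is catalytic and enantioselective, and insertion of rhodium carbenes into C–H bonds next to ether oxygen is an established reaction type. On precedent and on robustness of the precursor it is stronger than the chosen key step.
- Against it: A1 has no oxygen at C3. A later enolate oxidation would have to set C3 trans under base, the condition that opens ring C and erodes C2.
- Against it: the carbene of A2 is an acceptor-only carbene. It can form an oxonium ylide at O8a followed by a [1,2]-benzyl shift, insert into the C–H bonds of the C5 methoxy group, or attack the geranyl alkenes.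
- Against it: ring A of A2 must still be made by substitution of a phloroglucinol, so the C6 against C8 and O5 against O7 problems remain, and the two methoxymethyl ethers need acid next to the geranyl chain.
- Comparison: the chosen route gives up precedent in one step. In return both stereocenters are in place before ring closure, ring A regiochemistry is fixed by construction, and the endgame uses fluoride only.

Alternative 2: The C4a–C5 bond is cut. Mg(OMe)2 converts the dihydropyranone keto ester A4 into its extended enolate, C4a attacks the ester carbonyl C5, and enolisation aromatises ring A to give A3.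
- For it: the folding is biomimetic, the geranyl group sits unambiguously on C6 because it is the substituent of the β-keto ester carbon, and Claisen-type aromatisation of polyketo esters is well known. On geranyl regiocontrol it equals the chosen strategy, and on precedent it is stronger.
- Against it: A3 has both O5 and O7 free, and the target needs the methyl group on O5, the hydrogen-bonded and least nucleophilic hydroxyl. That costs protection of O7, a forced methylation under base and a deprotection, all on a base-sensitive dihydroflavonol.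
- Against it: C3 of A4 is α to the C4 carbonyl and β to the ring oxygen, so the basic cyclisation invites epimerisation and ring opening.
- Against it: acid removal of the methoxymethyl ethers would take place with the geranyl chain flanked by two free phenols.
- Comparison: the chosen route brings the O5 methyl group in as part of the methoxyalkyne, so no phenol ever has to be differentiated.

Alternative 3: The O1–C2 bond is cut. Anodic oxidation of the free ring B phenol of A6 gives the para-quinone methide A7, and the C8a hydroxyl adds to C2 trans to the resident C3 oxygen to give A5.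
- For it: only C3 needs an asymmetric step, since C2 follows under substrate control. No chemical oxidant is needed, and oxa-Michael closure onto quinone methides is a known way to flavanoids. On precedent and on simplicity of the precursor it is stronger than the chosen key step.
- Against it: ring A of A6 is itself a free, electron-rich phenol next to two trisubstituted alkenes, so oxidation at ring B alone is doubtful.
- Against it: A7 carries an acidic hydrogen at C3 between the ketone and the quinone methide, so tautomerisation to the chalcone-type enol ether would destroy the only preset stereocenter.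
- Against it: ring A again comes from phloroglucinol substitution, and the methoxymethyl ether at O7 again needs acid.
- Comparison: the chosen route has no oxidation on a geranylated polyphenol and no phloroglucinol chemistry; it pays with a longer and more delicate diyne.

Key step: step 14

## Route

Remark: 16, 17 and 18 are carried as mixtures of epimers at the new carbinol carbon, which step 11 turns into the carbonyl carbon C4; atoms are given flavanoid numbers (O1, C2, C3, C4, C4a, C5 to C8, C8a) throughout.

Step 1
Reactants: 1 4-bromophenol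
Product: 2 (4-bromophenoxy)triisopropylsilane
Conditions: i-Pr3SiCl, imidazole, DMF, 23 °C
Reagents that add atoms: chlorotriisopropylsilane, CC(C)[Si](Cl)(C(C)C)C(C)C
Why: Standard silylation of a phenol; the bulky triisopropylsilyl ether is chosen because it has to survive an aryllithium, a potassium alkoxide and two alkyllithium steps and still leave with fluoride at the end.

Step 2
Reactants: 3 methyl (4S)-2,2-dimethyl-1,3-dioxolane-4-carboxylate
Product: 4 (4S)-N-methoxy-N,2,2-trimethyl-1,3-dioxolane-4-carboxamide
Conditions: MeNH(OMe)·HCl, i-PrMgCl, THF, −20 → 0 °C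
Reagents that add atoms: N,O-dimethylhydroxylamine hydrochloride, CNOC.Cl
Why: Aminolysis of the ester by the magnesium amide (Weinreb amide formation); the α-alkoxy stereocenter is not enolised at this temperature.

Step 3
Reactants: 2 (4-bromophenoxy)triisopropylsilane; 4 (4S)-N-methoxy-N,2,2-trimethyl-1,3-dioxolane-4-carboxamide
Product: 6 [(4S)-2,2-dimethyl-1,3-dioxolan-4-yl][4-(triisopropylsilyloxy)phenyl]methanone, via aryllithium 5 (not isolated)
Conditions: n-BuLi, THF, −78 °C; then 4, −78 → 0 °C; aq NH4Cl
Reagents that add atoms: none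
Why: Bromine–lithium exchange followed by Weinreb ketone synthesis; the chelated tetrahedral intermediate prevents a second addition and the para silyl ether cannot migrate to the carbanion.

Step 4
Reactants: 6 [(4S)-2,2-dimethyl-1,3-dioxolan-4-yl][4-(triisopropylsilyloxy)phenyl]methanone
Product: 7 (R)-[(4S)-2,2-dimethyl-1,3-dioxolan-4-yl][4-(triisopropylsilyloxy)phenyl]methanol
Conditions: Zn(BH4)2, Et2O, −30 °C
Reagents that add atoms: none
Why: Chelation-controlled (Cram cyclic) reduction of an α-alkoxy ketone: zinc bridges the carbonyl oxygen and the ring oxygen on C3, and hydride should add to the face away from the dioxolane CH2, which sets C2 as R, anti to O3.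

Step 5
Reactants: 7 (R)-[(4S)-2,2-dimethyl-1,3-dioxolan-4-yl][4-(triisopropylsilyloxy)phenyl]methanol; 8 trichloroethylene
Product: 10 (4S)-4-[(R)-{[(E)-1,2-dichloroethenyl]oxy}[4-(triisopropylsilyloxy)phenyl]methyl]-2,2-dimethyl-1,3-dioxolane, via potassium alkoxide 9 (not isolated)
Conditions: KH, THF, 0 → 23 °C; then 8, −50 → 23 °C
Reagents that add atoms: none
Why: Known dichlorovinyl ether synthesis for secondary alcohols: the alkoxide adds to the chloroalkyne formed from 8 by loss of HCl and the vinyl anion is protonated trans. The alkoxide has no β-carbonyl and no silyl ether on a neighbouring oxygen, and the C2–O bond is not broken, so C2 is retained.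

Step 6
Reactants: 10 (4S)-4-[(R)-{[(E)-1,2-dichloroethenyl]oxy}[4-(triisopropylsilyloxy)phenyl]methyl]-2,2-dimethyl-1,3-dioxolane
Product: 11 (2S,3R)-3-{[(E)-1,2-dichloroethenyl]oxy}-3-[4-(triisopropylsilyloxy)phenyl]propane-1,2-diol
Conditions: AcOH–H2O (4:1), 40 °C
Reagents that add atoms: none
Why: Hydrolysis of a terminal acetonide under weak acid; the two chlorine atoms make the vinyl ether far less basic than a normal enol ether, and aryl silyl ethers are stable to acetic acid.

Step 7
Reactants: 11 (2S,3R)-3-{[(E)-1,2-dichloroethenyl]oxy}-3-[4-(triisopropylsilyloxy)phenyl]propane-1,2-diol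
Product: 12 (2S,3R)-3-{[(E)-1,2-dichloroethenyl]oxy}-1,2-bis(triethylsilyloxy)-3-[4-(triisopropylsilyloxy)phenyl]propane
Conditions: Et3SiOTf, 2,6-lutidine, CH2Cl2, −78 → 0 °C
Reagents that add atoms: triethylsilyl trifluoromethanesulfonate, CC[Si](CC)(CC)OS(=O)(=O)C(F)(F)F
Why: Exhaustive silylation of a 1,2-diol with a silyl triflate and a hindered base; triethylsilyl is chosen because its primary ether can be oxidised directly in step 8 while its secondary ether stays until the end.

Step 8
Reactants: 12 (2S,3R)-3-{[(E)-1,2-dichloroethenyl]oxy}-1,2-bis(triethylsilyloxy)-3-[4-(triisopropylsilyloxy)phenyl]propane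
Product: 13 (2R,3R)-3-{[(E)-1,2-dichloroethenyl]oxy}-2-(triethylsilyloxy)-3-[4-(triisopropylsilyloxy)phenyl]propanal
Conditions: (COCl)2, DMSO, CH2Cl2, −78 → −30 °C; Et3N, −78 → −20 °C
Reagents that add atoms: none
Why: Swern oxidation applied to a bis-triethylsilyl ether: the activated sulfoxide displaces the primary silyl group only, and the alkoxysulfonium salt collapses to the aldehyde; the secondary silyl ether and the stereocenters stay, provided the amine is used cold.

Step 9
Reactants: 13 (2R,3R)-3-{[(E)-1,2-dichloroethenyl]oxy}-2-(triethylsilyloxy)-3-[4-(triisopropylsilyloxy)phenyl]propanal; 14 chloroacetaldehyde dimethyl acetal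
Product: 16 (4S,5R)-5-{[(E)-1,2-dichloroethenyl]oxy}-1-methoxy-4-(triethylsilyloxy)-5-[4-(triisopropylsilyloxy)phenyl]pent-1-yn-3-ol (both C3 epimers), via lithium methoxyacetylide 15 (not isolated)
Conditions: 14, Et2NH, n-BuLi, THF, 0 °C; then 13, −78 °C; aq NH4Cl
Reagents that add atoms: none
Why: Threefold elimination of 14 with lithium diethylamide gives the acetylide, which adds to the aldehyde at −78 °C faster than it enolises it; the amide is used slightly short of three equivalents so that none is left to attack the dichlorovinyl ether.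

Step 10
Reactants: 16 (4S,5R)-5-{[(E)-1,2-dichloroethenyl]oxy}-1-methoxy-4-(triethylsilyloxy)-5-[4-(triisopropylsilyloxy)phenyl]pent-1-yn-3-ol (both C3 epimers)
Product: 18 (4S,5R)-5-(ethynyloxy)-1-methoxy-4-(triethylsilyloxy)-5-[4-(triisopropylsilyloxy)phenyl]pent-1-yn-3-ol (both C3 epimers), via dilithio alkynyl ether 17 (not isolated)
Conditions: n-BuLi (3.3 equiv), THF, −78 °C; MeOH, −78 °C
Reagents that add atoms: none
Why: Second stage of the dichlorovinyl ether route to ethynyl ethers: after deprotonation of the hydroxyl, dehydrochlorination gives the chloroalkynyl ether and chlorine–lithium exchange gives the lithium alkynyl ether, which is protonated cold; at this stage the molecule offers the base nothing but an alkoxide.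

Step 11
Reactants: 18 (4S,5R)-5-(ethynyloxy)-1-methoxy-4-(triethylsilyloxy)-5-[4-(triisopropylsilyloxy)phenyl]pent-1-yn-3-ol (both C3 epimers)
Product: 19 (4R,5R)-5-(ethynyloxy)-1-methoxy-4-(triethylsilyloxy)-5-[4-(triisopropylsilyloxy)phenyl]pent-1-yn-3-one
Conditions: Dess–Martin periodinane, NaHCO3, CH2Cl2, 0 °C
Reagents that add atoms: none
Why: Buffered hypervalent iodine oxidation of a propargylic alcohol; both epimers converge on one ynone, and the neutral medium spares the two ynol ethers and the α-stereocenter. 19 is used at once.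

Step 12
Reactants: 20 geranyl bromide; 21 ethynylmagnesium bromide
Product: 22 (4E)-5,9-dimethyldeca-4,8-dien-1-yne
Conditions: CuCl (5 mol %), THF, 0 → 50 °C
Reagents that add atoms: none
Why: Copper-catalysed coupling of an allylic bromide with an alkynyl Grignard reagent, which substitutes at the primary carbon and keeps the E alkene; the Grignard reagent is used in excess to avoid double alkylation.

Step 13
Reactants: 22 (4E)-5,9-dimethyldeca-4,8-dien-1-yne
Product: 25 {[(4E)-5,9-dimethyldeca-4,8-dien-1-yn-1-yl]oxy}triisopropylsilane, via lithium acetylide 23 (not isolated), via lithium ynolate 24 (not isolated)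
Conditions: n-BuLi, THF, −78 °C; t-BuOOH/LiN(SiMe3)2, −78 → 0 °C; i-Pr3SiOTf, −78 → 0 °C
Reagents that add atoms: tert-butyl hydroperoxide, CC(C)(C)OO; triisopropylsilyl trifluoromethanesulfonate, CC(C)[Si](OS(=O)(=O)C(F)(F)F)(C(C)C)C(C)C
Why: Known oxidation of a lithium acetylide by lithium tert-butyl peroxide to the ynolate, which the bulky silyl triflate traps on oxygen; the terminal alkyne is far more acidic than the doubly allylic CH2, and the peroxide does not epoxidise unactivated alkenes.

Step 14
Reactants: 19 (4R,5R)-5-(ethynyloxy)-1-methoxy-4-(triethylsilyloxy)-5-[4-(triisopropylsilyloxy)phenyl]pent-1-yn-3-one; 25 {[(4E)-5,9-dimethyldeca-4,8-dien-1-yn-1-yl]oxy}triisopropylsilane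
Product: 26 (2R,3R)-6-[(2E)-3,7-dimethylocta-2,6-dien-1-yl]-5-methoxy-3-(triethylsilyloxy)-7-(triisopropylsilyloxy)-2-[4-(triisopropylsilyloxy)phenyl]-2,3-dihydro-4H-chromen-4-one
Conditions: [Rh(cod)2]BF4 (10 mol %), (R)-BINAP (10 mol %), H2 then Ar, CH2Cl2, 23 °C; 25 (2 equiv), 19 added over 2 h
Reagents that add atoms: none
Why: Proposed new method: oxidative coupling of the two tethered alkynes of 19 at the cationic monovalent rhodium–BINAP fragment should give a rhodacyclopentadiene in which C4a–C8a is formed and rhodium sits on C5 and C8; insertion of 25 and reductive elimination then form C5–C6 and C7–C8 and release the arene. The closest known reaction type is the [2+2+2] cycloaddition of tethered 1,6- and 1,7-diynes with monoalkynes, alkynyl ethers and ynamides included, under this catalyst at room temperature; an alkoxy ynone, a terminal ethynyl ether and a siloxyalkyne have not been combined in it. Ring C closes in the oxidative coupling as a six-membered oxacycle enforced by the four-atom tether C4–C3–C2–O1, and ring A closes in the reductive elimination as the new benzene ring, whose aromaticity makes the sequence irreversible. No stereocenter is formed, and C2 and C3 are spectators because the medium is neutral and aprotic and the temperature stays at 23 °C, below the onset of sigmatropic or retro-ene loss of the benzylic ethynyl ether. The step needs cross-selectivity over self-coupling of the diyne, which slow addition of 19 to an excess of 25 should secure. It also needs the orientation C6 to C5 and C7 to C8: the triisopropylsilyloxy terminus should avoid the methoxy-bearing C5 and pair with the unsubstituted C8, and the nucleophilic carbon of 25 (C6) is matched with the electrophilic β-carbon of the ynone (C5) while its ketene-like carbon (C7) is matched with the nucleophilic terminal carbon of the ethynyl ether (C8).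

Step 15
Reactants: 26 (2R,3R)-6-[(2E)-3,7-dimethylocta-2,6-dien-1-yl]-5-methoxy-3-(triethylsilyloxy)-7-(triisopropylsilyloxy)-2-[4-(triisopropylsilyloxy)phenyl]-2,3-dihydro-4H-chromen-4-one
Product: 27 (2R,3R)-6-[(2E)-3,7-dimethylocta-2,6-dien-1-yl]-3,7-dihydroxy-2-(4-hydroxyphenyl)-5-methoxy-2,3-dihydro-4H-chromen-4-one
Conditions: Bu4NF, AcOH, THF, 0 → 23 °C
Reagents that add atoms: none
Why: Fluoride cleavage of two aryl silyl ethers and one secondary silyl ether; acetic acid keeps the phenoxides protonated, so ring C should not open and C2 and C3 should not epimerise, and the geranyl chain never meets a strong acid.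

## Compound list

1 | 4-bromophenol | Oc1ccc(Br)cc1 | starting material
2 | (4-bromophenoxy)triisopropylsilane | CC(C)[Si](Oc1ccc(Br)cc1)(C(C)C)C(C)C | intermediate
3 | methyl (4S)-2,2-dimethyl-1,3-dioxolane-4-carboxylate | COC(=O)[C@@H]1COC(C)(C)O1 | starting material
4 | (4S)-N-methoxy-N,2,2-trimethyl-1,3-dioxolane-4-carboxamide | CON(C)C(=O)[C@@H]1COC(C)(C)O1 | intermediate
5 | [4-(triisopropylsilyloxy)phenyl]lithium | [Li]c1ccc(O[Si](C(C)C)(C(C)C)C(C)C)cc1 | intermediate
6 | [(4S)-2,2-dimethyl-1,3-dioxolan-4-yl][4-(triisopropylsilyloxy)phenyl]methanone | O=C(c1ccc(O[Si](C(C)C)(C(C)C)C(C)C)cc1)[C@@H]1COC(C)(C)O1 | intermediate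
7 | (R)-[(4S)-2,2-dimethyl-1,3-dioxolan-4-yl][4-(triisopropylsilyloxy)phenyl]methanol | O[C@H](c1ccc(O[Si](C(C)C)(C(C)C)C(C)C)cc1)[C@@H]1COC(C)(C)O1 | intermediate
8 | trichloroethylene | ClC=C(Cl)Cl | starting material
9 | potassium (R)-[(4S)-2,2-dimethyl-1,3-dioxolan-4-yl][4-(triisopropylsilyloxy)phenyl]methanolate | [K+].[O-][C@H](c1ccc(O[Si](C(C)C)(C(C)C)C(C)C)cc1)[C@@H]1COC(C)(C)O1 | intermediate
10 | (4S)-4-[(R)-{[(E)-1,2-dichloroethenyl]oxy}[4-(triisopropylsilyloxy)phenyl]methyl]-2,2-dimethyl-1,3-dioxolane | Cl/C=C(/Cl)O[C@H](c1ccc(O[Si](C(C)C)(C(C)C)C(C)C)cc1)[C@@H]1COC(C)(C)O1 | intermediate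
11 | (2S,3R)-3-{[(E)-1,2-dichloroethenyl]oxy}-3-[4-(triisopropylsilyloxy)phenyl]propane-1,2-diol | Cl/C=C(/Cl)O[C@H](c1ccc(O[Si](C(C)C)(C(C)C)C(C)C)cc1)[C@@H](O)CO | intermediate
12 | (2S,3R)-3-{[(E)-1,2-dichloroethenyl]oxy}-1,2-bis(triethylsilyloxy)-3-[4-(triisopropylsilyloxy)phenyl]propane | Cl/C=C(/Cl)O[C@H](c1ccc(O[Si](C(C)C)(C(C)C)C(C)C)cc1)[C@@H](O[Si](CC)(CC)CC)CO[Si](CC)(CC)CC | intermediate
13 | (2R,3R)-3-{[(E)-1,2-dichloroethenyl]oxy}-2-(triethylsilyloxy)-3-[4-(triisopropylsilyloxy)phenyl]propanal | Cl/C=C(/Cl)O[C@H](c1ccc(O[Si](C(C)C)(C(C)C)C(C)C)cc1)[C@@H](O[Si](CC)(CC)CC)C=O | intermediate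
14 | chloroacetaldehyde dimethyl acetal | COC(CCl)OC | starting material
15 | lithium methoxyacetylide | [Li]C#COC | intermediate
16 | (4S,5R)-5-{[(E)-1,2-dichloroethenyl]oxy}-1-methoxy-4-(triethylsilyloxy)-5-[4-(triisopropylsilyloxy)phenyl]pent-1-yn-3-ol, both C3 epimers | COC#CC(O)[C@H](O[Si](CC)(CC)CC)[C@@H](c1ccc(O[Si](C(C)C)(C(C)C)C(C)C)cc1)O/C(Cl)=C\Cl | intermediate
17 | lithium (4S,5R)-5-[(lithioethynyl)oxy]-1-methoxy-4-(triethylsilyloxy)-5-[4-(triisopropylsilyloxy)phenyl]pent-1-yn-3-olate, both C3 epimers | COC#CC(O[Li])[C@H](O[Si](CC)(CC)CC)[C@@H](c1ccc(O[Si](C(C)C)(C(C)C)C(C)C)cc1)OC#C[Li] | intermediate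
18 | (4S,5R)-5-(ethynyloxy)-1-methoxy-4-(triethylsilyloxy)-5-[4-(triisopropylsilyloxy)phenyl]pent-1-yn-3-ol, both C3 epimers | COC#CC(O)[C@H](O[Si](CC)(CC)CC)[C@@H](c1ccc(O[Si](C(C)C)(C(C)C)C(C)C)cc1)OC#C | intermediate
19 | (4R,5R)-5-(ethynyloxy)-1-methoxy-4-(triethylsilyloxy)-5-[4-(triisopropylsilyloxy)phenyl]pent-1-yn-3-one | COC#CC(=O)[C@H](O[Si](CC)(CC)CC)[C@@H](c1ccc(O[Si](C(C)C)(C(C)C)C(C)C)cc1)OC#C | intermediate
20 | geranyl bromide | BrC/C=C(\C)CCC=C(C)C | starting material
21 | ethynylmagnesium bromide | C#C[Mg]Br | starting material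
22 | (4E)-5,9-dimethyldeca-4,8-dien-1-yne | C#CC/C=C(\C)CCC=C(C)C | intermediate
23 | [(4E)-5,9-dimethyldeca-4,8-dien-1-yn-1-yl]lithium | [Li]C#CC/C=C(\C)CCC=C(C)C | intermediate
24 | lithium (4E)-5,9-dimethyldeca-4,8-dien-1-yn-1-olate | [Li]OC#CC/C=C(\C)CCC=C(C)C | intermediate
25 | {[(4E)-5,9-dimethyldeca-4,8-dien-1-yn-1-yl]oxy}triisopropylsilane | CC(C)[Si](OC#CC/C=C(\C)CCC=C(C)C)(C(C)C)C(C)C | intermediate
26 | (2R,3R)-6-[(2E)-3,7-dimethylocta-2,6-dien-1-yl]-5-methoxy-3-(triethylsilyloxy)-7-(triisopropylsilyloxy)-2-[4-(triisopropylsilyloxy)phenyl]-2,3-dihydro-4H-chromen-4-one | COc1c(C/C=C(\C)CCC=C(C)C)c(O[Si](C(C)C)(C(C)C)C(C)C)cc2c1C(=O)[C@H](O[Si](CC)(CC)CC)[C@@H](c1ccc(O[Si](C(C)C)(C(C)C)C(C)C)cc1)O2 | intermediate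
27 | (2R,3R)-6-[(2E)-3,7-dimethylocta-2,6-dien-1-yl]-3,7-dihydroxy-2-(4-hydroxyphenyl)-5-methoxy-2,3-dihydro-4H-chromen-4-one | COc1c(C/C=C(\C)CCC=C(C)C)c(O)cc2c1C(=O)[C@H](O)[C@@H](c1ccc(O)cc1)O2 | target

## Step count and least certain steps

Total step count: 15. Longest linear sequence: 12 steps (steps 1, 3 to 11, 14 and 15).

Step 14 (key step). The diyne may couple with itself or through its terminal ethynyl ether instead of taking up 25. The siloxyalkyne may insert in the reverse orientation. Traces of acid from the BF4 salt may hydrate the siloxyalkyne or start its cyclisation onto the geranyl alkene. The benzylic ethynyl ether may rearrange if the reaction is slow enough to need warming.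

The fallback uses known chalcone chemistry; it sets out from 20 and comes back at 27.
- 2,4,6-Trihydroxyacetophenone is C-alkylated with 20 in aqueous KOH to give 1-(3-geranyl-2,4,6-trihydroxyphenyl)ethanone F1.
- MOMCl and i-Pr2NEt protect the two less hindered hydroxyls to give the bis(methoxymethyl) ether F2.
- The remaining chelated hydroxyl next to the geranyl group is methylated (Me2SO4, K2CO3, acetone) to give the methyl ether F3.
- Claisen–Schmidt condensation with 4-(methoxymethoxy)benzaldehyde (KOH, EtOH) gives the chalcone F4.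
- Juliá–Colonna epoxidation (poly-L-leucine, urea–H2O2, DBU, THF) gives the (2R,3S)-epoxy ketone F5.
- HCl in MeOH removes the three methoxymethyl groups; the freed hydroxyl ortho to the carbonyl opens the epoxide at the benzylic carbon with inversion and gives 27.

This fallback has the regiochemical and acid problems that the key step was meant to avoid.

Step 4. Chelation by the ketal oxygen may be too weak, so that hydride delivery loses its facial preference and the syn alcohol forms alongside 7.

Step 8. The amine base may cause β-elimination of the dichlorovinyloxy group or epimerisation at C3 of the new aldehyde, and the activated sulfoxide may not fully discriminate between the two silyl ethers. The fallback sets out from 12 and comes back at 13. HF·pyridine buffered with pyridine (THF, 0 °C) cleaves only the primary silyl ether to give (2S,3R)-3-{[(E)-1,2-dichloroethenyl]oxy}-2-(triethylsilyloxy)-3-[4-(triisopropylsilyloxy)phenyl]propan-1-ol F6. Dess–Martin periodinane with NaHCO3 then oxidises F6 to 13 without any amine.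

Step 10. The triethylsilyl group may migrate from O3 to the neighbouring lithium alkoxide, and the dianion may react sluggishly, so that elimination stops at the chloroalkynyl ether. The fallback sets out from 16 and comes back at 18. The hydroxyl of 16 is capped with Me3SiCl and imidazole to give the trimethylsilyl ether F7. n-BuLi (2.2 equiv, −78 °C) followed by MeOH then gives the ethynyl ether F8. K2CO3 in MeOH at 0 °C removes only the trimethylsilyl group and returns 18.

## Further compounds

F1 | step 14 | 1-{3-[(2E)-3,7-dimethylocta-2,6-dien-1-yl]-2,4,6-trihydroxyphenyl}ethanone | CC(=O)c1c(O)cc(O)c(C/C=C(\C)CCC=C(C)C)c1O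
F2 | step 14 | 1-{3-[(2E)-3,7-dimethylocta-2,6-dien-1-yl]-2-hydroxy-4,6-bis(methoxymethoxy)phenyl}ethanone | CC(=O)c1c(OCOC)cc(OCOC)c(C/C=C(\C)CCC=C(C)C)c1O
F3 | step 14 | 1-{3-[(2E)-3,7-dimethylocta-2,6-dien-1-yl]-2-methoxy-4,6-bis(methoxymethoxy)phenyl}ethanone | CC(=O)c1c(OCOC)cc(OCOC)c(C/C=C(\C)CCC=C(C)C)c1OC
F4 | step 14 | (2E)-1-{3-[(2E)-3,7-dimethylocta-2,6-dien-1-yl]-2-methoxy-4,6-bis(methoxymethoxy)phenyl}-3-[4-(methoxymethoxy)phenyl]prop-2-en-1-one | COCOc1ccc(/C=C/C(=O)c2c(OCOC)cc(OCOC)c(C/C=C(\C)CCC=C(C)C)c2OC)cc1
F5 | step 14 | {3-[(2E)-3,7-dimethylocta-2,6-dien-1-yl]-2-methoxy-4,6-bis(methoxymethoxy)phenyl}{(2R,3S)-3-[4-(methoxymethoxy)phenyl]oxiran-2-yl}methanone | COc1c(C/C=C(\C)CCC=C(C)C)c(OCOC)cc(OCOC)c1C(=O)[C@@H]1O[C@H]1c1ccc(OCOC)cc1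
F6 | step 8 | (2S,3R)-3-{[(E)-1,2-dichloroethenyl]oxy}-2-(triethylsilyloxy)-3-[4-(triisopropylsilyloxy)phenyl]propan-1-ol | Cl/C=C(/Cl)O[C@H](c1ccc(O[Si](C(C)C)(C(C)C)C(C)C)cc1)[C@@H](O[Si](CC)(CC)CC)CO
F7 | step 10 | (4R,5R)-5-{[(E)-1,2-dichloroethenyl]oxy}-1-methoxy-4-(triethylsilyloxy)-5-[4-(triisopropylsilyloxy)phenyl]-3-(trimethylsilyloxy)pent-1-yne, both C3 epimers | COC#CC(O[Si](C)(C)C)[C@H](O[Si](CC)(CC)CC)[C@@H](c1ccc(O[Si](C(C)C)(C(C)C)C(C)C)cc1)O/C(Cl)=C\Cl
F8 | step 10 | (4R,5R)-5-(ethynyloxy)-1-methoxy-4-(triethylsilyloxy)-5-[4-(triisopropylsilyloxy)phenyl]-3-(trimethylsilyloxy)pent-1-yne, both C3 epimers | COC#CC(O[Si](C)(C)C)[C@H](O[Si](CC)(CC)CC)[C@@H](c1ccc(O[Si](C(C)C)(C(C)C)C(C)C)cc1)OC#C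
A1 | alternative 1 | (2S)-6-[(2E)-3,7-dimethylocta-2,6-dien-1-yl]-5-methoxy-7-(methoxymethoxy)-2-[4-(methoxymethoxy)phenyl]-2,3-dihydro-4H-chromen-4-one | COc1c(C/C=C(\C)CCC=C(C)C)c(OCOC)cc2c1C(=O)C[C@@H](c1ccc(OCOC)cc1)O2
A2 | alternative 1 | 2-diazo-1-{3-[(2E)-3,7-dimethylocta-2,6-dien-1-yl]-2-methoxy-4-(methoxymethoxy)-6-{[4-(methoxymethoxy)phenyl]methoxy}phenyl}ethanone | COc1c(C/C=C(\C)CCC=C(C)C)c(OCOC)cc(OCc2ccc(OCOC)cc2)c1C(=O)C=[N+]=[N-]
A3 | alternative 2 | (2R,3R)-6-[(2E)-3,7-dimethylocta-2,6-dien-1-yl]-5,7-dihydroxy-3-(methoxymethoxy)-2-[4-(methoxymethoxy)phenyl]-2,3-dihydro-4H-chromen-4-one | Oc1c(C/C=C(\C)CCC=C(C)C)c(O)cc2c1C(=O)[C@H](OCOC)[C@@H](c1ccc(OCOC)cc1)O2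
A4 | alternative 2 | methyl 2-[(2E)-3,7-dimethylocta-2,6-dien-1-yl]-4-{(2R,3R)-3-(methoxymethoxy)-2-[4-(methoxymethoxy)phenyl]-4-oxo-3,4-dihydro-2H-pyran-6-yl}-3-oxobutanoate | COC(=O)C(C/C=C(\C)CCC=C(C)C)C(=O)CC1=CC(=O)[C@H](OCOC)[C@@H](c2ccc(OCOC)cc2)O1
A5 | alternative 3 | (2R,3R)-3-(tert-butyldimethylsilyloxy)-6-[(2E)-3,7-dimethylocta-2,6-dien-1-yl]-2-(4-hydroxyphenyl)-5-methoxy-7-(methoxymethoxy)-2,3-dihydro-4H-chromen-4-one | COc1c(C/C=C(\C)CCC=C(C)C)c(OCOC)cc2c1C(=O)[C@H](O[Si](C)(C)C(C)(C)C)[C@@H](c1ccc(O)cc1)O2
A6 | alternative 3 | (2R)-2-(tert-butyldimethylsilyloxy)-1-{3-[(2E)-3,7-dimethylocta-2,6-dien-1-yl]-6-hydroxy-2-methoxy-4-(methoxymethoxy)phenyl}-3-(4-hydroxyphenyl)propan-1-one | COc1c(C/C=C(\C)CCC=C(C)C)c(OCOC)cc(O)c1C(=O)[C@H](O[Si](C)(C)C(C)(C)C)Cc1ccc(O)cc1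
A7 | alternative 3 | (2R)-2-(tert-butyldimethylsilyloxy)-1-{3-[(2E)-3,7-dimethylocta-2,6-dien-1-yl]-6-hydroxy-2-methoxy-4-(methoxymethoxy)phenyl}-3-(4-oxocyclohexa-2,5-dien-1-ylidene)propan-1-one | COc1c(C/C=C(\C)CCC=C(C)C)c(OCOC)cc(O)c1C(=O)[C@H](O[Si](C)(C)C(C)(C)C)C=C1C=CC(=O)C=C1
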